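Two questions stand below, and for the second I fold the givens into one dimensionless number.

| flask | starting material | partner | time |
|---|---|---|---|
| blue | 0.150 M | 0.450 M |  |
| amber | 0.150 M | 0.230 M |  |
| teal | 0.750 M | 0.450 M | 19 min |

| blue run: time / min | blue run: [target] / M | amber run: time / min | amber run: [target] / M |
|---|---|---|---|
| 2.7 | 0.0289 | 2.7 | 0.0161 |
| 5.4 | 0.0468 | 5.4 | 0.0255 |
| 8.1 | 0.0620 | 8.1 | 0.0357 |
| 11 | 0.0793 | 11 | 0.0485 |
| 14 | 0.0895 | 14 | 0.0544 |
| 16 | 0.1000 | 16 | 0.0548 |
| 19 | 0.1098 | 19 | 0.0651 |

(each reading ± 0.002 M)

- the power of [partner] that the first rate follows, about the charge of the blue run; measure it at two percent of starting material made into target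
- target in the teal run at 19 min, as a share of the starting material charged

- Overall: starting material + partner -> target.
- Constant volume, constant temperature.
- Bound and free are read together.
- "The second partner" is partner.
- An order is taken over about fifteen percent of the charge, up and down.

For the first, I compare the two runs where nearly equal target has been made, 0.0468 M at 5.4 min in the blue run and 0.0485 M at 11 min in the amber run: the mean rate of amber over blue is 0.509 for a partner charge ratio of 0.511, so my reading of the order in partner is 1.01, taken over a wider span than the one asked.

With an order near one, rate divided by partner is a specific rate of partner loss, pseudo-first-order in partner where starting material changes little. In the blue run it is 0.0203 min⁻¹ over the first 5.4 min, at a mean starting material of 0.127 M, but 0.0116 min⁻¹ between 14 min and 19 min, at a mean starting material of 0.0504 M. That reads as an order in starting material of 0.609, lower than the plain value of one that serves as my zero, and the scatter leaves that late rate uncertain by about 13.9%.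

In the teal run partner is the limiting reagent, with a ceiling of 60.0% of the starting material charged. A first pass at the full charge gives 0.306 M of target, so the mean starting material is 0.597 M. The exposure, meaning the specific rate at that mean, scaled from blue, times the time, is 0.992. Target is then the partner charge times one minus e to the minus exposure, or 37.8% of the starting material charged. One number is enough if the specific rate moves little, and in my teal reckoning it falls by a factor of 1.34.

The forecast gave 0.9 and 46%, holding that “Both runs fit simple second-order kinetics”. The flask gives 1.0 and 37.5%.

    starting material ⇌ intermediate, settled at all times (0.1630)
    intermediate + partner → target (2.172 L mol⁻¹ min⁻¹)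
    2 starting material ⇌ idle substrate dimer, settled at all times (9.550 L mol⁻¹)

Throughout the teal run, starting material stood in fast equilibrium with the intermediate and the idle substrate dimer while the intermediate met partner and gave target, and partner came down to 0.168 M. That end corresponds to an exposure of 0.983 against my 0.992, and the same exposure rule, with amber's own mean starting material, gives 0.0709 M of target in the amber run at 19 min, where the reading is 0.0651 M.

The earlier runs and the new flask are simulated on assumed constants; the scatter is artificial.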